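**Plan**

Ring numbering: cyclobutane C1 and C2 carry the two (2,2'-bithiophen-5-yl)ethynyl arms (trans, both R, C2-symmetric); C3 and C4 are methylenes.
Retrosynthesis: the C1–C(sp) bond of one arm is cut first (decarboxylative alkynylation of a C1 carboxylic acid), then the ring bonds C1–C2 and C1–C4 together, then the C(sp)–C(carbinol) bond of the other arm (acetylide acylation).
Enabling feature: in the four-membered ring, C1 is flanked by the propargylic stereocentre C2 and the methylene C4, so C1 can be the central carbon of dimethyl malonate and C2–C3–C4 a 1,3-bis-mesylate whose alkynyl carbinol carbon becomes C2.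
Forward order: aldehyde → terminal alkyne → ynone → (R)-carbinol → bis-mesylate; the cyclobutane, the only ring formed, closes in step 8; one ester is then excised and the other exchanged for the second arm.
Stereochemistry: C2 stems from a Noyori transfer hydrogenation and is relayed with SN2 inversion during ring closure; C1 is set last by trans-selective alkynylation of the C1 radical.

Key step: step 8

Remark: compounds 15, 16 and 17 are carried as mixtures of C1 epimers, because C1 becomes a planar radical in step 12. TsDPEN stands for N-(p-toluenesulfonyl)-1,2-diphenylethane-1,2-diamine.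

**Route**

Step 1
Reactants: 1 2,2'-bithiophene-5-carbaldehyde
Product: 2 5-ethynyl-2,2'-bithiophene
Conditions: Bestmann–Ohira reagent, K2CO3, MeOH, 0 °C → 25 °C
Reagents that add atoms: dimethyl (1-diazo-2-oxopropyl)phosphonate (Bestmann–Ohira reagent), COP(=O)(OC)C(=[N+]=[N-])C(C)=O
Why: Seyferth–Gilbert homologation in the Bestmann–Ohira variant, in which methanolysis of the acetyl group releases the diazomethylphosphonate anion, this olefinates the non-enolisable heteroaryl aldehyde, and loss of N2 with a 1,2-shift converts the alkylidene carbene into the terminal alkyne.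

Step 2
Reactants: 3 methyl 3-hydroxypropanoate
Product: 4 methyl 3-[(tert-butyldimethylsilyl)oxy]propanoate
Conditions: TBSCl, imidazole, CH2Cl2, 0 °C → 25 °C
Reagents that add atoms: tert-butyldimethylsilyl chloride, CC(C)(C)[Si](C)(C)Cl
Why: Routine silyl ether protection of an unhindered primary alcohol, which leaves the methyl ester untouched.

Step 3
Reactants: 4 methyl 3-[(tert-butyldimethylsilyl)oxy]propanoate
Product: 5 3-[(tert-butyldimethylsilyl)oxy]-N-methoxy-N-methylpropanamide
Conditions: MeNH(OMe)·HCl, iPrMgCl, THF, −20 °C → 0 °C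
Reagents that add atoms: N,O-dimethylhydroxylamine hydrochloride, CNOC.Cl
Why: Weinreb amide formation by aminolysis of the ester with the magnesium amide generated in the flask, run cold so that the β-silyloxy group is not eliminated.

Step 4
Reactants: 2 5-ethynyl-2,2'-bithiophene; 5 3-[(tert-butyldimethylsilyl)oxy]-N-methoxy-N-methylpropanamide
Product: 7 1-(2,2'-bithiophen-5-yl)-5-[(tert-butyldimethylsilyl)oxy]pent-1-yn-3-one, via lithium acetylide 6 (not isolated)
Conditions: 2, n-BuLi, THF, −78 °C; then 5, −78 °C → −20 °C; inverse quench into cold aq. NH4Cl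
Reagents that add atoms: none
Why: Weinreb ketone synthesis, in which the alkyne C–H is deprotonated in preference to any thiophene C–H, the chelated tetrahedral adduct prevents over-addition, and the cold inverse quench keeps the liberated hydroxylamine from adding to the ynone.

Step 5
Reactants: 7 1-(2,2'-bithiophen-5-yl)-5-[(tert-butyldimethylsilyl)oxy]pent-1-yn-3-one
Product: 8 (3R)-1-(2,2'-bithiophen-5-yl)-5-[(tert-butyldimethylsilyl)oxy]pent-1-yn-3-ol
Conditions: RuCl[(R,R)-TsDPEN](p-cymene) (2 mol %, pre-treated with KOH to the 16-electron amido complex), iPrOH, 25 °C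
Reagents that add atoms: none
Why: Noyori asymmetric transfer hydrogenation of an α,β-acetylenic ketone, in which the alkyne plays the role of the π-substituent in the six-membered hydride-transfer transition state, so that the (R,R)-ligand should deliver hydride to the face that gives the (R)-carbinol while triple bond, thiophenes and silyl ether stay intact.

Step 6
Reactants: 8 (3R)-1-(2,2'-bithiophen-5-yl)-5-[(tert-butyldimethylsilyl)oxy]pent-1-yn-3-ol
Product: 9 (3R)-5-(2,2'-bithiophen-5-yl)pent-4-yne-1,3-diol
Conditions: Bu4NF, THF, 0 °C → 25 °C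
Reagents that add atoms: none
Why: Fluoride-induced desilylation of a primary silyl ether, which does not touch the carbinol stereocentre.

Step 7
Reactants: 9 (3R)-5-(2,2'-bithiophen-5-yl)pent-4-yne-1,3-diol
Product: 10 (3R)-5-(2,2'-bithiophen-5-yl)pent-4-yne-1,3-diyl dimethanesulfonate
Conditions: MsCl, Et3N, CH2Cl2, −30 °C; cold aqueous work-up, used without storage
Reagents that add atoms: methanesulfonyl chloride, CS(=O)(=O)Cl
Why: Twofold O-sulfonylation through the sulfene pathway, which breaks no C–O bond and so retains the (R)-configuration; low temperature and a short reaction time keep chloride from displacing the propargylic mesylate.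

Step 8
Reactants: 10 (3R)-5-(2,2'-bithiophen-5-yl)pent-4-yne-1,3-diyl dimethanesulfonate; 11 dimethyl malonate
Product: 14 dimethyl (2S)-2-[(2,2'-bithiophen-5-yl)ethynyl]cyclobutane-1,1-dicarboxylate, via sodium dimethyl malonate 12 (not isolated), via monoalkylated mesylate 13 (not isolated)
Conditions: 11, NaH (2.2 equiv), THF/DMF (8:1), 0 °C; then 10 added slowly (about 0.05 M), 0 °C → 55 °C
Reagents that add atoms: none
Why: This is the twofold malonate alkylation of a 1,3-bis-electrophile, the classical entry to cyclobutane-1,1-dicarboxylates: enolate 12 displaces the unhindered primary mesylate of 10 to give 13, the remaining NaH generates the tertiary malonate carbanion, and this attacks the propargylic carbon opposite the leaving group and expels the second mesylate. The cyclobutane closes in a 4-exo-tet mode, C1–C4 being formed first and C1–C2 second. C2 is the only stereocentre of 14 and is controlled by the (R)-configured C–O bond from step 5, which should be transferred with inversion because the adjacent alkyne accelerates SN2 displacement, the closest analogy being the inversion of secondary propargylic sulfonates by stabilised carbanions. The step needs substitution to win over E2 elimination to the enyne, over SN2' attack and over ionisation to the bithienyl-stabilised propargyl cation: the malonate carbanion is soft and weakly basic, the tether rules out SN2' in the ring-closing event because it would place an allene in a six-membered ring, and the mainly ethereal medium free of halide and Lewis acid disfavours ionisation. Should the enolate attack the propargylic mesylate first, closure at the primary carbon leads to the same 14 with the same inversion, so the order of the two displacements does not change the outcome. Moderate dilution favours ring closure over a second intermolecular alkylation.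

Step 9
Reactants: 14 dimethyl (2S)-2-[(2,2'-bithiophen-5-yl)ethynyl]cyclobutane-1,1-dicarboxylate
Product: 15 methyl (2R)-2-[(2,2'-bithiophen-5-yl)ethynyl]cyclobutane-1-carboxylate (mixture of C1 epimers)
Conditions: LiCl, H2O, DMSO, 140 °C
Reagents that add atoms: none
Why: Krapcho dealkoxycarbonylation, in which chloride demethylates one ester, the carboxylate loses CO2 and the ester enolate is protonated by water, while C2 carries no acidic hydrogen and should keep its configuration (its descriptor changes from S to R only through the priority change at C1).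

Step 10
Reactants: 15 methyl (2R)-2-[(2,2'-bithiophen-5-yl)ethynyl]cyclobutane-1-carboxylate (mixture of C1 epimers)
Product: 16 (2R)-2-[(2,2'-bithiophen-5-yl)ethynyl]cyclobutane-1-carboxylic acid (mixture of C1 epimers)
Conditions: LiOH·H2O, THF/MeOH/H2O, 25 °C; then 1 M HCl, 0 °C
Reagents that add atoms: lithium hydroxide, [Li+].[OH-]
Why: Ordinary ester saponification; any epimerisation it causes is confined to C1, whose configuration is erased later.

Step 11
Reactants: 16 (2R)-2-[(2,2'-bithiophen-5-yl)ethynyl]cyclobutane-1-carboxylic acid (mixture of C1 epimers)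
Product: 17 4,5,6,7-tetrachloro-1,3-dioxoisoindolin-2-yl (2R)-2-[(2,2'-bithiophen-5-yl)ethynyl]cyclobutane-1-carboxylate (mixture of C1 epimers)
Conditions: N-hydroxytetrachlorophthalimide, N,N'-diisopropylcarbodiimide, DMAP (cat.), CH2Cl2, 25 °C
Reagents that add atoms: N-hydroxytetrachlorophthalimide, ON1C(=O)c2c(Cl)c(Cl)c(Cl)c(Cl)c2C1=O
Why: Steglich-type carbodiimide esterification, which gives the redox-active ester needed for single-electron decarboxylation.

Step 12
Reactants: 17 4,5,6,7-tetrachloro-1,3-dioxoisoindolin-2-yl (2R)-2-[(2,2'-bithiophen-5-yl)ethynyl]cyclobutane-1-carboxylate (mixture of C1 epimers); 2 5-ethynyl-2,2'-bithiophene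
Product: 20 cardopatine [(1R,2R)-1,2-bis[(2,2'-bithiophen-5-yl)ethynyl]cyclobutane], via alkynylmagnesium chloride 18 (not isolated), via alkynylzinc chloride 19 (not isolated)
Conditions: 2 (2.5 equiv), iPrMgCl·LiCl, THF, 0 °C → 25 °C; ZnCl2, 25 °C; then 17, NiCl2·glyme (20 mol %), 4,4'-di-tert-butyl-2,2'-bipyridine (40 mol %), THF/DMF, 25 °C
Reagents that add atoms: none
Why: Nickel-catalysed decarboxylative alkynylation of a redox-active ester with an alkynylzinc reagent, here made by magnesiation of the alkyne C–H with iPrMgCl (which leaves the thiophene C–H bonds alone) and transmetalation to zinc, in which electron transfer from low-valent nickel fragments the ester with loss of CO2 to the planar C1 cyclobutyl radical common to both epimers, and the bipyridine-ligated alkynylnickel species should capture it on the face away from the C2 arm, so that reductive elimination sets C1 trans to C2 and gives the (1R,2R) product (any cis product is the meso compound and lowers yield, not enantiomeric purity).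

**Compound list**

1 | 2,2'-bithiophene-5-carbaldehyde | O=Cc1ccc(-c2cccs2)s1 | starting material
2 | 5-ethynyl-2,2'-bithiophene | C#Cc1ccc(-c2cccs2)s1 | intermediate
3 | methyl 3-hydroxypropanoate | COC(=O)CCO | starting material
4 | methyl 3-[(tert-butyldimethylsilyl)oxy]propanoate | COC(=O)CCO[Si](C)(C)C(C)(C)C | intermediate
5 | 3-[(tert-butyldimethylsilyl)oxy]-N-methoxy-N-methylpropanamide | CON(C)C(=O)CCO[Si](C)(C)C(C)(C)C | intermediate
6 | lithium (2,2'-bithiophen-5-yl)acetylide | [Li]C#Cc1ccc(-c2cccs2)s1 | intermediate (not isolated)
7 | 1-(2,2'-bithiophen-5-yl)-5-[(tert-butyldimethylsilyl)oxy]pent-1-yn-3-one | CC(C)(C)[Si](C)(C)OCCC(=O)C#Cc1ccc(-c2cccs2)s1 | intermediate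
8 | (3R)-1-(2,2'-bithiophen-5-yl)-5-[(tert-butyldimethylsilyl)oxy]pent-1-yn-3-ol | CC(C)(C)[Si](C)(C)OCC[C@@H](O)C#Cc1ccc(-c2cccs2)s1 | intermediate
9 | (3R)-5-(2,2'-bithiophen-5-yl)pent-4-yne-1,3-diol | OCC[C@@H](O)C#Cc1ccc(-c2cccs2)s1 | intermediate
10 | (3R)-5-(2,2'-bithiophen-5-yl)pent-4-yne-1,3-diyl dimethanesulfonate | CS(=O)(=O)OCC[C@@H](OS(C)(=O)=O)C#Cc1ccc(-c2cccs2)s1 | intermediate
11 | dimethyl malonate | COC(=O)CC(=O)OC | starting material
12 | sodium dimethyl malonate (sodium enolate of 11) | COC(=O)[CH-]C(=O)OC.[Na+] | intermediate (not isolated)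
13 | dimethyl 2-[(3R)-5-(2,2'-bithiophen-5-yl)-3-(methanesulfonyloxy)pent-4-yn-1-yl]propanedioate | COC(=O)C(CC[C@@H](OS(C)(=O)=O)C#Cc1ccc(-c2cccs2)s1)C(=O)OC | intermediate (not isolated)
14 | dimethyl (2S)-2-[(2,2'-bithiophen-5-yl)ethynyl]cyclobutane-1,1-dicarboxylate | COC(=O)C1(C(=O)OC)CC[C@H]1C#Cc1ccc(-c2cccs2)s1 | intermediate
15 | methyl (2R)-2-[(2,2'-bithiophen-5-yl)ethynyl]cyclobutane-1-carboxylate, C1 epimer mixture | COC(=O)C1CC[C@H]1C#Cc1ccc(-c2cccs2)s1 | intermediate
16 | (2R)-2-[(2,2'-bithiophen-5-yl)ethynyl]cyclobutane-1-carboxylic acid, C1 epimer mixture | OC(=O)C1CC[C@H]1C#Cc1ccc(-c2cccs2)s1 | intermediate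
17 | 4,5,6,7-tetrachloro-1,3-dioxoisoindolin-2-yl (2R)-2-[(2,2'-bithiophen-5-yl)ethynyl]cyclobutane-1-carboxylate, C1 epimer mixture | O=C(ON1C(=O)c2c(Cl)c(Cl)c(Cl)c(Cl)c2C1=O)C1CC[C@H]1C#Cc1ccc(-c2cccs2)s1 | intermediate
18 | [(2,2'-bithiophen-5-yl)ethynyl]magnesium chloride | Cl[Mg]C#Cc1ccc(-c2cccs2)s1 | intermediate (not isolated)
19 | [(2,2'-bithiophen-5-yl)ethynyl]zinc chloride | Cl[Zn]C#Cc1ccc(-c2cccs2)s1 | intermediate (not isolated)
20 | cardopatine, (1R,2R)-1,2-bis[(2,2'-bithiophen-5-yl)ethynyl]cyclobutane | C(#C[C@@H]1CC[C@H]1C#Cc1ccc(-c2cccs2)s1)c1ccc(-c2cccs2)s1 | target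

**Step count**

Total step count: 12.
Longest linear sequence: 11 steps (steps 2 to 12, from methyl 3-hydroxypropanoate 3 to 20).

**Steps most likely to fail**

Step 8. E2 loss of the secondary mesylate, or partial ionisation at the propargylic carbon, may outpace the slow four-membered ring closure at a secondary centre and lower both yield and enantiomeric purity. The fallback separates the two alkylations and reverses their order; it sets out from 8 and comes back at 14. Alcohol 8 would be mesylated (MsCl, Et3N, CH2Cl2, −30 °C) to (3R)-1-(2,2'-bithiophen-5-yl)-5-[(tert-butyldimethylsilyl)oxy]pent-1-yn-3-yl methanesulfonate F1. An excess of sodium dimethyl malonate in THF/DMF at 0 °C to 25 °C would displace this single propargylic mesylate intermolecularly with inversion to give dimethyl 2-[(3R)-1-(2,2'-bithiophen-5-yl)-5-[(tert-butyldimethylsilyl)oxy]pent-1-yn-3-yl]propanedioate F2. HF·pyridine in THF would free the primary alcohol, dimethyl 2-[(3R)-1-(2,2'-bithiophen-5-yl)-5-hydroxypent-1-yn-3-yl]propanedioate F3, which would be mesylated at once, before it can lactonise, to dimethyl 2-[(3R)-1-(2,2'-bithiophen-5-yl)-5-(methanesulfonyloxy)pent-1-yn-3-yl]propanedioate F4. NaH in THF would then close the ring at the unhindered primary carbon and return 14. The stereocentre is thus set in an intermolecular SN2 step that can be driven with excess nucleophile at low temperature, and the ring closure takes place where elimination and ionisation are not an issue.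

Step 12. Facial discrimination at the C1 radical may be poor because the neighbouring alkynyl group is slim, and the alkynylzinc reagent may be consumed by oxidative homocoupling. The fallback keeps the ester carbon as the first alkyne carbon and sets the trans relationship thermodynamically; it sets out from 15 and comes back at 20. Ester 15 would be equilibrated towards its trans epimer (NaOMe, MeOH) and reduced with iBu2AlH (CH2Cl2, −78 °C) to (1R,2R)-2-[(2,2'-bithiophen-5-yl)ethynyl]cyclobutane-1-carbaldehyde F5. Bestmann–Ohira homologation (K2CO3, MeOH), under which residual cis aldehyde keeps epimerising, would give 5-{[(1R,2R)-2-ethynylcyclobutyl]ethynyl}-2,2'-bithiophene F6. Sonogashira coupling of F6 with commercial 5-bromo-2,2'-bithiophene (PdCl2(PPh3)2, CuI, Et3N, THF, 50 °C) would deliver 20.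

Step 9. Chloride may open the activated cyclobutane at the propargylic C2, or reversible heterolysis of the C1–C2 bond at 140 °C may erode the configuration at C2. The fallback avoids nucleophilic halide and the highest temperature; it sets out from 14 and comes back at 16. Diester 14 would be saponified (KOH, MeOH/H2O, 60 °C, then cold dilute HCl) to (2S)-2-[(2,2'-bithiophen-5-yl)ethynyl]cyclobutane-1,1-dicarboxylic acid F7. Thermal decarboxylation of this malonic acid in pyridine at 100–115 °C would give acid 16 directly, bypassing 15.

**Further compounds**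

F1 | step 8 | (3R)-1-(2,2'-bithiophen-5-yl)-5-[(tert-butyldimethylsilyl)oxy]pent-1-yn-3-yl methanesulfonate | CC(C)(C)[Si](C)(C)OCC[C@@H](OS(C)(=O)=O)C#Cc1ccc(-c2cccs2)s1
F2 | step 8 | dimethyl 2-[(3R)-1-(2,2'-bithiophen-5-yl)-5-[(tert-butyldimethylsilyl)oxy]pent-1-yn-3-yl]propanedioate | COC(=O)C(C(=O)OC)[C@@H](CCO[Si](C)(C)C(C)(C)C)C#Cc1ccc(-c2cccs2)s1
F3 | step 8 | dimethyl 2-[(3R)-1-(2,2'-bithiophen-5-yl)-5-hydroxypent-1-yn-3-yl]propanedioate | COC(=O)C(C(=O)OC)[C@@H](CCO)C#Cc1ccc(-c2cccs2)s1
F4 | step 8 | dimethyl 2-[(3R)-1-(2,2'-bithiophen-5-yl)-5-(methanesulfonyloxy)pent-1-yn-3-yl]propanedioate | COC(=O)C(C(=O)OC)[C@@H](CCOS(C)(=O)=O)C#Cc1ccc(-c2cccs2)s1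
F5 | step 12 | (1R,2R)-2-[(2,2'-bithiophen-5-yl)ethynyl]cyclobutane-1-carbaldehyde | O=C[C@@H]1CC[C@H]1C#Cc1ccc(-c2cccs2)s1
F6 | step 12 | 5-{[(1R,2R)-2-ethynylcyclobutyl]ethynyl}-2,2'-bithiophene | C#C[C@@H]1CC[C@H]1C#Cc1ccc(-c2cccs2)s1
F7 | step 9 | (2S)-2-[(2,2'-bithiophen-5-yl)ethynyl]cyclobutane-1,1-dicarboxylic acid | OC(=O)C1(C(=O)O)CC[C@H]1C#Cc1ccc(-c2cccs2)s1
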